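The numbers of this flask are invented, and the outcome is calculated.

I must choose the next run.

L 1.5 M; Z 1.35 M; Q 0.0300 M; time 8.0 min

    L + Q → L.Q (k1 = 0.0542 /M/s)
    Z ⇌ X, rate k2*(cs2 - [X]) while solid is left; crystals form when [X] > cs2 (cs2 = 1.2 M, k2 = 0.0242 /s)
    L ⇌ E, rate k3*(cs3 - [E]) while solid is left; crystals form when [E] > cs3 (cs3 = 0.77 M, k3 = 0.0116 /s)
    E + X → E.X (k4 = 0.00390 /M/s)

1. how much E.X there is at 8.0 min, in percent of the L charged
2. concentration of E in solution at 2.0 min, in percent of saturation
3. the change that raises the amount of E.X at 8.0 min, in percent of the L charged most ("none" if none brings more than 2 percentage points) (Sunday's / Thursday's / Monday's / Tuesday's / none)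
4. amount of E.X at 8.0 min, in percent of the L charged, after Tuesday's

- Sunday's: doubling the dissolution coefficient of step 2, all else as stated
- Thursday's: doubling the dissolution coefficient of step 3, all else as stated
- Monday's: doubling the solubility in step 2, all else as stated
- Tuesday's: doubling the solubility in step 3, all else as stated

- as a solid, counted per litre of solution: L, Z
- at the start none of Z is in solution
- at the start none of L is in solution
- E means what is dissolved; the solid is not counted in it
- run time (flask): 8.0 min

Z, at 1.35 M, stands below L even after Q has taken 0.0300 M of it, so Z is the limiting reagent, and its balance sets a ceiling for E.X of 90.0% of the L charged. How much of that ceiling is reached depends on E. While solid L lasts, E is fed in proportion to its distance below solubility and used in proportion to E times X. I take X as Xa, the lesser of its solubility and its charge, 1.20 M. Feed and use then balance at a standing level of E, Es = cs3·k3/(k3 + k4·Xa), which is 0.549 M, a quasi-steady state reached with a delay of 1.02 min.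

So I reckon E at 2.0 min at 61.2% of saturation. I let the unreacted share of Z decay exponentially at k4·Es after the delay, which gives 53.2% at 8.0 min.

For the next run, k2 does not enter this reckoning, and cs2 enters through Xa, which the charge of Z then holds at 1.35 M. Doubling k3 gives 60.3%, and doubling cs3 gives 75.0%. That last figure is too high, since E and E.X together would exceed the L charged. I still choose Tuesday's change, as a judgement and not as a result of this reckoning, and I expect a yield below 75.0%.

The forecast, holding that “the two changes to step 2 do little because X is already plentiful early on”, gives 53%, 61%, Tuesday's and 64%.

The simulation gives 53.7%, 63.5%, Tuesday's with a gain of 11 percentage points, and 64.3%.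

At 8.00 min in this flask E is made 1.19 times as fast as it is used, each step taken net. At 4.00 min this flask holds E at 0.559 M and X at 0.952 M, which is less than the 1.20 M I took.

With 0.81 M of Z, the ceiling is 54.0% and Xa is that charge, so the standing level is 0.605 M, higher than 0.549 M, and the reckoning gives 33.6%. The computed result for that flask is 34.7%.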